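## Structural features

The target is a doubly linked biflavonoid. A 3-hydroxyflavanone (aromatic ring A, pyranone ring C, 4-hydroxyphenyl ring B on C2) is joined to aromatic ring D of a (2S)-flavan (4-hydroxyphenyl ring E on C2'') by the C3–C8'' bond and by the ketal oxygen C2–O7''. This makes a dihydrofuran ring F that is cis-fused to ring C along C2–C3.

C2 (an aryl O,O-ketal, R) and C3 (a tertiary carbinol next to the C4 ketone, R) are adjacent and fully substituted. Their relative configuration is forced by the cis ring fusion, so the only independent stereochemical task is the absolute configuration of C3 relative to the remote C2'' (S).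

The fragile groups are the ketal at C2 (ionises readily under acid), the alpha-ketol C3(OH)–C4=O (acyloin-type shifts), the benzylic C–O bonds at C2 and C2'' (hydrogenolysis, ionisation), and two phloroglucinol-type rings with six phenols (oxidants, electrophiles).

The real difficulty is twofold: the congestion at C3, which carries C2, C4 and the di-ortho-substituted C8'', and raising C2 to the ketal oxidation level while an oxidisable flavan is present.

The key step exploits the fact that O1–C2–C3(OH)–C4(=O) with ring A is a dihydroflavonol whose carbinol carbon C3 carries one extra aryl group (C8'' of ring D). That unit is the ring-opened form of an alpha-aryl chalcone epoxide attacked at C2 by the ortho oxygen of ring A.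

## Logic of the disconnections

22 ⇒ 21. The three O–CH2Ph bonds (O5, O7, O4''') are cut. The phenols of rings A and E have to be masked through basic, organometallic and oxidative steps, and benzyl is removed last under neutral conditions. The demand is that hydrogenolysis stops before the benzylic C2–O and C2''–O bonds are touched.

21 ⇒ 19 (through 20). The ketal bond C2–O7'' (ring F) and the two O–CH2OCH3 bonds on ring D are cut. Ketal exchange at an ionisable C2 is the mildest way to close ring F, and only the cis fusion is possible, so C2 need not be controlled before this point. The gain is the loss of a ring and of one stereocentre. The demand is an acid treatment that removes the MOM groups without ionising C2''–O or shifting a group from C3 to C2.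

19 ⇒ 18. The C2–OCH3 bond is cut back to C2–H. A free 4-hydroxyl on ring B makes C2–H the one position para-benzylic to a phenol, so a quinone can take hydride there selectively. The gain is a return to the flavanone oxidation level; the demand is chemoselectivity over the flavan positions C2'' and C4''.

18 ⇒ 17. The O–allyl bond on ring B is cut. Ring B must be a neutral ether during nucleophilic epoxidation, because a phenoxide there would switch off the enone. Allyl is the one group that can be removed without affecting benzyl, MOM or the ketol.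

17 ⇒ 14 (through 16 and 15). The C2–O1 and C3–O bonds are cut, which opens ring C and removes both new stereocentres. The quaternary carbinol becomes one carbon of a trisubstituted enone. The demands are catalyst control of the enone face, opening of the epoxide at C2 rather than C3, and a ring A oxygen that stays masked until the epoxide exists. A free hydroxyl ortho to the carbonyl is therefore not carried in 14: under base such alpha-aryl chalcones close by oxa-Michael addition to 2,3-diarylchroman-4-ones. The SEM ether is the correction.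

14 ⇒ 12 + 13. The C2=C3 double bond is cut by an aldol-type condensation. This separates ring B as a commercial aldehyde and leaves an activated methylene ketone. The demand is E geometry (aroyl trans to ring B) in a crowded alkene.

12 ⇒ 11 + 8. The CH2–C8'' bond is cut by enolate arylation. This joins the two halves convergently, without the strong acid of a nitrile acylation, which MOM ethers and the flavan would not tolerate. The demand is coupling of a di-ortho-substituted, electron-rich aryl bromide.

11 ⇒ 10 ⇒ 9. The O–SEM bond and then two O–benzyl bonds are cut. Hydrogen bonding to the acetyl group differentiates the three hydroxyls of 9 without extra steps.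

8 ⇒ 7. The C8''–Br bond is cut. The demand is bromination at C8'' and not at C6''.

7 ⇒ 6. The O1''–C2'' bond is cut. The stereocentre is moved to a carbinol that is made by asymmetric reduction; the demand is clean inversion at a benzylic carbon.

6 ⇒ 5 ⇒ 4. The carbinol C–H bond and then the two C–H bonds of the saturated chain are cut. The demand is reduction of C=C without loss of the benzyl ether, then enantioface-selective hydride transfer.

4 ⇒ 2 + 3. The C=C bond is cut by a crossed aldol condensation, which gives ring D with C4'' and ring E with C2'' and C3'' from two simple aromatics.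

2 ⇒ 1. Two O–CH2OCH3 bonds are cut; the hydroxyl that stays free is the one that later becomes O1''.

## Other disconnections considered

Alternative 1: The cut removes C4–C4a, C3–C4 and C2–O7'' at once. In the forward direction zerovalent palladium would join the alkynylphenol A1, carbon monoxide and the aryl iodide A2 to give the 3-aroyl-2-arylbenzofuran A3. The sequence is oxidative addition, CO insertion, anti oxypalladation by the 7''-phenol and reductive elimination.
- In its favour: it is a three-component, highly convergent assembly and makes no stereocentre, so the catalyst need not be chiral. C2 arrives at the enol-ether oxidation level, so no late C–H oxidation is needed. On that point it is better than the chosen plan.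
- Against it: the hindered, electron-rich iodide A2 favours direct (non-carbonylative) arylation to a 2,3-diarylbenzofuran. A1 needs a free 7''-hydroxyl beside a protected 5''-oxygen, which costs protecting-group steps.
- The stereochemical problem is only postponed. The tetrasubstituted, acyl-deactivated C2=C3 bond of A3 must then be oxidised on one face relative to the remote C2'' before the ring A phenol closes ring C. Only electrophilic oxidants would do this, and they compete for the electron-rich rings.
- Comparison: on structure the two plans are equal, since in both only the face at C3 matters and C2 follows from the cis fusion. On mechanism the chosen plan is stronger, because nucleophilic epoxidation of a trisubstituted enone has chiral catalysts and spares electron-rich arenes. On step economy the alternative is about equal overall.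

Alternative 2: The cut removes C3–O and C2–O7'' from the epoxide of the 3-arylflavone A4. In the forward direction an enantioselective epoxidation of C2=C3 of A4 would be followed by attack of the 7''-phenol at C2 to give the pentabenzyl ether A5.
- In its favour: A5 is one hydrogenolysis from the target, so the end-game is about three steps shorter than in the chosen plan, and C2 never needs a separate oxidation. On both points it is better. A4 could come from 12 by C-aroylation and cyclodehydration, so fragment assembly is equal.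
- Against it: the C2=C3 bond of a flavone is tetrasubstituted, part of a vinylogous ester and flanked by two aryl groups. Nucleophilic oxidants would add at C2 and open ring C. Electrophilic ones (dimethyldioxirane) would also attack the free phenol and the trialkoxyarenes. No dependable chiral catalyst exists for this substrate class.
- The furan closure is a 5-endo opening that can only proceed through the C2 oxocarbenium ion. This is acceptable because the fusion must be cis.
- Comparison: the structural logic is the same as in the chosen plan with O1 and O7'' exchanging roles. The chosen plan is preferred only because its stereo-determining oxidation stands on firmer ground.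

Alternative 3: The cut removes C3–C8''. In the forward direction Tl(NO3)3 (or PhI(OAc)2) in methanol would oxidise the 2'-hydroxychalcone A6, in which ring D is the beta-aryl group. Ring D would migrate to the alpha carbon, and acid would close ring C to give the isoflavone A7.
- In its favour: the crowded C3–C8'' bond is made by a 1,2-shift of a very electron-rich aryl group, which migrates readily. This avoids both the hindered enolate arylation and the congested condensation, and on that point it is better than the chosen plan.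
- Against it: A7 still lacks ring B, the C3 hydroxyl and the C2 ketal. It would need conjugate arylation at C2 of a hindered 3-arylchromone with enantiocontrol, enolate hydroxylation at C3 (controlled only indirectly through C2), and then the same C2–H oxidation as in the chosen plan. That is at least three more operations.
- The thallium salt is toxic and can attack the trialkoxyarene.
- Comparison: it is equal in the end-game, because it converges on a compound of the type of 17. It is worse in step count and in the directness of C3 control.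

Key step: step 11

Remarks on the chemistry (before the steps):
- Numbering: flavanone unit C2–C8a with ring A; flavan unit C2''–C8a'' with ring D; ring B on C2; ring E on C2''.
- Assumption: the facial preference that cinchonidinium phase-transfer catalysts show with chalcone (beta carbon becomes R) is taken to carry over to 14; if it does not, the pseudo-enantiomeric cinchoninium salt is used.
- The descriptor of C3 changes from S (17, 18) to R (19–22) only because C2 gains priority over C4 when it becomes a ketal carbon; the arrangement in space is unchanged.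
- SEM = 2-(trimethylsilyl)ethoxymethyl; MOM = methoxymethyl.

## Steps

Step 1
Reactants: 1 2,4,6-trihydroxybenzaldehyde
Product: 2 2-hydroxy-4,6-bis(methoxymethoxy)benzaldehyde
Conditions: MOMCl (2.1 equiv), i-Pr2NEt (2.5 equiv), CH2Cl2, 0 °C to rt
Reagents that add atoms: chloromethyl methyl ether, COCCl
Why: Williamson-type acetalisation (MOM protection); the two non-chelated phenoxides react and the hydroxyl hydrogen-bonded to the formyl group, the later O1'', should stay free.

Step 2
Reactants: 2 2-hydroxy-4,6-bis(methoxymethoxy)benzaldehyde; 3 1-[4-(benzyloxy)phenyl]ethan-1-one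
Product: 4 (2E)-1-[4-(benzyloxy)phenyl]-3-[2-hydroxy-4,6-bis(methoxymethoxy)phenyl]prop-2-en-1-one
Conditions: KOH (aq., excess), EtOH, rt; neutralised with aq. NH4Cl
Reagents that add atoms: none
Why: Claisen–Schmidt (crossed aldol) condensation of a non-enolisable aldehyde with a methyl ketone; elimination under thermodynamic control should give the E enone, and the acetals are stable to base.

Step 3
Reactants: 4 (2E)-1-[4-(benzyloxy)phenyl]-3-[2-hydroxy-4,6-bis(methoxymethoxy)phenyl]prop-2-en-1-one
Product: 5 1-[4-(benzyloxy)phenyl]-3-[2-hydroxy-4,6-bis(methoxymethoxy)phenyl]propan-1-one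
Conditions: H2 (1 atm), 10% Pd/C, Ph2S (0.01 equiv), EtOAc, rt
Reagents that add atoms: none
Why: Heterogeneous catalytic hydrogenation; the sulfide-poisoned palladium catalyst should saturate the enone C=C and spare the benzyl ether, the aryl ketone and the MOM acetals.

Step 4
Reactants: 5 1-[4-(benzyloxy)phenyl]-3-[2-hydroxy-4,6-bis(methoxymethoxy)phenyl]propan-1-one
Product: 6 (1R)-1-[4-(benzyloxy)phenyl]-3-[2-hydroxy-4,6-bis(methoxymethoxy)phenyl]propan-1-ol
Conditions: RuCl(p-cymene)[(R,R)-TsDPEN] (2 mol %), HCO2Na (5 equiv), H2O–DMF, 40 °C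
Reagents that add atoms: none
Why: Noyori-type asymmetric transfer hydrogenation of an aryl alkyl ketone; the (R,R)-diamine complex should deliver hydride to the Si face and give the (R)-carbinol, and the neutral formate medium leaves the acetals and the phenol alone.

Step 5
Reactants: 6 (1R)-1-[4-(benzyloxy)phenyl]-3-[2-hydroxy-4,6-bis(methoxymethoxy)phenyl]propan-1-ol
Product: 7 (2S)-2-[4-(benzyloxy)phenyl]-5,7-bis(methoxymethoxy)chromane
Conditions: PPh3 (1.3 equiv), DIAD (1.3 equiv), THF (dilute), 0 °C
Reagents that add atoms: none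
Why: Intramolecular Mitsunobu etherification (6-exo-tet); the phenol displaces the alkoxyphosphonium group with inversion, so the (R)-carbinol should become the (S)-configured C2''.

Step 6
Reactants: 7 (2S)-2-[4-(benzyloxy)phenyl]-5,7-bis(methoxymethoxy)chromane
Product: 8 (2S)-2-[4-(benzyloxy)phenyl]-8-bromo-5,7-bis(methoxymethoxy)chromane
Conditions: NBS (1.0 equiv), CH2Cl2, −40 to 0 °C, dark
Reagents that add atoms: N-bromosuccinimide, O=C1CCC(=O)N1Br
Why: Electrophilic aromatic bromination; in 5,7-dioxygenated flavans C8 (between the ring oxygen and one alkoxy group) is the most reactive and least encumbered position, so monobromination is expected there and not at C6 or on ring E.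

Step 7
Reactants: 9 1-(2,4,6-trihydroxyphenyl)ethan-1-one
Product: 10 1-[2,4-bis(benzyloxy)-6-hydroxyphenyl]ethan-1-one
Conditions: BnBr (2.1 equiv), K2CO3 (2.2 equiv), DMF, rt
Reagents that add atoms: benzyl bromide, BrCc1ccccc1
Why: Williamson etherification; the hydroxyl chelated to the acetyl group is the least nucleophilic, so two equivalents of benzyl bromide should leave exactly that one free.

Step 8
Reactants: 10 1-[2,4-bis(benzyloxy)-6-hydroxyphenyl]ethan-1-one
Product: 11 1-[2,4-bis(benzyloxy)-6-{[2-(trimethylsilyl)ethoxy]methoxy}phenyl]ethan-1-one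
Conditions: NaH (1.2 equiv), SEMCl (1.2 equiv), DMF, 0 °C to rt
Reagents that add atoms: 2-(trimethylsilyl)ethoxymethyl chloride, C[Si](C)(C)CCOCCl
Why: Williamson-type acetalisation of the sodium phenoxide; SEM is chosen because it survives strong base and palladium and is later removed by fluoride without acid, which the epoxide would not tolerate.

Step 9
Reactants: 11 1-[2,4-bis(benzyloxy)-6-{[2-(trimethylsilyl)ethoxy]methoxy}phenyl]ethan-1-one; 8 (2S)-2-[4-(benzyloxy)phenyl]-8-bromo-5,7-bis(methoxymethoxy)chromane
Product: 12 1-[2,4-bis(benzyloxy)-6-{[2-(trimethylsilyl)ethoxy]methoxy}phenyl]-2-{(2S)-2-[4-(benzyloxy)phenyl]-5,7-bis(methoxymethoxy)chroman-8-yl}ethan-1-one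
Conditions: Pd2(dba)3 (2.5 mol %), P(t-Bu)3·HBF4 (6 mol %), NaOt-Bu (2.2 equiv), toluene, 70 °C; 11 in slight excess
Reagents that add atoms: none
Why: Palladium-catalysed ketone alpha-arylation: oxidative addition of zerovalent palladium into C8''–Br, enolate binding and C–C reductive elimination, with a bulky electron-rich phosphine for the di-ortho-substituted bromide; the hindered product enolate should not be arylated again.

Step 10
Reactants: 12 1-[2,4-bis(benzyloxy)-6-{[2-(trimethylsilyl)ethoxy]methoxy}phenyl]-2-{(2S)-2-[4-(benzyloxy)phenyl]-5,7-bis(methoxymethoxy)chroman-8-yl}ethan-1-one; 13 4-(prop-2-en-1-yloxy)benzaldehyde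
Product: 14 (2E)-3-[4-(allyloxy)phenyl]-1-[2,4-bis(benzyloxy)-6-{[2-(trimethylsilyl)ethoxy]methoxy}phenyl]-2-{(2S)-2-[4-(benzyloxy)phenyl]-5,7-bis(methoxymethoxy)chroman-8-yl}prop-2-en-1-one
Conditions: piperidine (0.5 equiv), AcOH (0.5 equiv), toluene, reflux, water removal (Dean–Stark); 13 in excess
Reagents that add atoms: none
Why: Knoevenagel-type aldol condensation of the doubly activated methylene through the iminium ion of the aldehyde; reversible elimination should give the E isomer (aroyl trans to ring B), the usual outcome for alpha-aryl chalcones, and the masked ring A oxygen cannot add to the enone.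

Step 11
Reactants: 14 (2E)-3-[4-(allyloxy)phenyl]-1-[2,4-bis(benzyloxy)-6-{[2-(trimethylsilyl)ethoxy]methoxy}phenyl]-2-{(2S)-2-[4-(benzyloxy)phenyl]-5,7-bis(methoxymethoxy)chroman-8-yl}prop-2-en-1-one
Product: 17 (2S,3S)-2-[4-(allyloxy)phenyl]-5,7-bis(benzyloxy)-3-{(2S)-2-[4-(benzyloxy)phenyl]-5,7-bis(methoxymethoxy)chroman-8-yl}-3-hydroxychroman-4-one (2-aryl and 3-hydroxyl trans), via SEM-protected (2S,3R)-epoxy ketone 15 (not isolated), via epoxy phenol 16 (not isolated)
Conditions: N-(9-anthracenylmethyl)-O-benzylcinchonidinium bromide (10 mol %), 30% aq. H2O2 (5 equiv), 50% aq. KOH (1 equiv), toluene, 0 °C; aqueous phase removed, organic phase washed (aq. Na2SO3), dried and concentrated without purification; then TBAF (3 equiv), THF–DMPU, 45 °C; aq. NH4Cl quench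
Reagents that add atoms: hydrogen peroxide, OO
Why: Hydroperoxide, paired with the chiral ammonium ion, adds to the beta carbon (the later C2) and the enolate closes onto the O–O bond to give the trans epoxide 15 (C3–O formed); fluoride then removes the SEM group and the ring A phenoxide of 16 attacks the benzylic epoxide carbon anti to the C–O bond, forming C2–O1 and closing ring C. The closest known reactions are the Weitz–Scheffer epoxidation of chalcones under cinchona phase-transfer catalysis and the Algar–Flynn–Oyamada-type cyclisation of 2'-hydroxychalcone epoxides to dihydroflavonols. Ring C closes in the 6-endo-tet mode; the 5-exo alternative would need substitution at the quaternary C3 flanked by the carbonyl and a di-ortho-substituted aryl group, whereas C2 is benzylic and activated by the 4-allyloxyphenyl ring. C3 is set by the catalyst, which chooses the enone face; because the epoxide keeps the E geometry, the configuration of the alpha carbon follows from that of the beta carbon, and the remote C2'' should have little influence. C2 is set by inversion in the opening and is erased later, so only C3 has to be right. The step needs epoxidation to precede phenoxide release, which the base-stable SEM ether secures, and it needs an oxidant that ignores the allyl ether and the electron-rich rings, which a nucleophilic peroxide does. Since 14 is a single enantiomer, the C3 epimer of 17 is a diastereomer and can be separated.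

Step 12
Reactants: 17 (2S,3S)-2-[4-(allyloxy)phenyl]-5,7-bis(benzyloxy)-3-{(2S)-2-[4-(benzyloxy)phenyl]-5,7-bis(methoxymethoxy)chroman-8-yl}-3-hydroxychroman-4-one
Product: 18 (2S,3S)-5,7-bis(benzyloxy)-3-{(2S)-2-[4-(benzyloxy)phenyl]-5,7-bis(methoxymethoxy)chroman-8-yl}-3-hydroxy-2-(4-hydroxyphenyl)chroman-4-one
Conditions: Pd(PPh3)4 (5 mol %), morpholine (5 equiv), THF, rt
Reagents that add atoms: none
Why: Tsuji–Trost deallylation; zerovalent palladium ionises the allyl aryl ether and morpholine takes up the allyl group, while benzyl ethers, MOM acetals and the ketol are inert.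

Step 13
Reactants: 18 (2S,3S)-5,7-bis(benzyloxy)-3-{(2S)-2-[4-(benzyloxy)phenyl]-5,7-bis(methoxymethoxy)chroman-8-yl}-3-hydroxy-2-(4-hydroxyphenyl)chroman-4-one
Product: 19 (3R)-5,7-bis(benzyloxy)-3-{(2S)-2-[4-(benzyloxy)phenyl]-5,7-bis(methoxymethoxy)chroman-8-yl}-3-hydroxy-2-(4-hydroxyphenyl)-2-methoxychroman-4-one (both C2 epimers, used together)
Conditions: DDQ (1.05 equiv), NaHCO3 (solid), MeOH–CH2Cl2 (1:4), −40 to 0 °C
Reagents that add atoms: methanol, CO
Why: Quinone dehydrogenation at the carbon para-benzylic to a free phenol; DDQ takes hydride from C2–H to give the quinone methide (oxocarbenium) and methanol traps it as the mixed ketal, which should be much faster at low temperature than attack on the non-phenolic flavan positions. Both C2 epimers ionise to the same cation in the next step.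

Step 14
Reactants: 19 (3R)-5,7-bis(benzyloxy)-3-{(2S)-2-[4-(benzyloxy)phenyl]-5,7-bis(methoxymethoxy)chroman-8-yl}-3-hydroxy-2-(4-hydroxyphenyl)-2-methoxychroman-4-one
Product: 21 (2R,3R,2''S)-tri-O-benzyl ether of 22 (benzyl on O5, O7 and O4'''; rings C and F cis-fused; free hydroxyls at C3, C4' and C5''), via MOM-free methoxy ketal 20 (not isolated)
Conditions: HCl (about 1 M), MeOH–THF, 35 °C; then evaporation and PPTS (cat.), CH2Cl2, rt
Reagents that add atoms: none
Why: Acid-catalysed transfer of the aryl MOM groups to methanol, then transketalisation: the C2 methoxy group ionises to the cation stabilised by O1 and the 4-hydroxyphenyl ring and the neighbouring 7''-hydroxyl closes ring F (5-exo-trig). Only the cis fusion is possible, so C3 dictates R at C2, and this fast five-ring closure is expected to outrun any 1,2-shift from C3.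

Step 15
Reactants: 21 (2R,3R,2''S)-tri-O-benzyl ether of 22
Product: 22 CNP0208300.2, (2R,3R)-3,5,7-trihydroxy-2-(4-hydroxyphenyl)chroman-4-one bridged from C3 to C8'' and from C2 through oxygen to C7'' of (2S)-5-hydroxy-2-(4-hydroxyphenyl)chromane
Conditions: H2 (1 atm), 10% Pd/C, EtOAc–MeOH, rt; stopped at full debenzylation
Reagents that add atoms: none
Why: Catalytic hydrogenolysis of three benzyl aryl ethers; the cyclic aryl ketal, the flavan C2''–O bond and the tertiary alpha-keto carbinol are cleaved far more slowly, and no stereocentre is touched.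

## Compound list

1 | 2,4,6-trihydroxybenzaldehyde | O=Cc1c(O)cc(O)cc1O | starting material
2 | 2-hydroxy-4,6-bis(methoxymethoxy)benzaldehyde | O=Cc1c(O)cc(OCOC)cc1OCOC | intermediate
3 | 1-[4-(benzyloxy)phenyl]ethan-1-one | CC(=O)c1ccc(OCc2ccccc2)cc1 | starting material
4 | (2E)-1-[4-(benzyloxy)phenyl]-3-[2-hydroxy-4,6-bis(methoxymethoxy)phenyl]prop-2-en-1-one | O=C(/C=C/c1c(O)cc(OCOC)cc1OCOC)c1ccc(OCc2ccccc2)cc1 | intermediate
5 | 1-[4-(benzyloxy)phenyl]-3-[2-hydroxy-4,6-bis(methoxymethoxy)phenyl]propan-1-one | O=C(CCc1c(O)cc(OCOC)cc1OCOC)c1ccc(OCc2ccccc2)cc1 | intermediate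
6 | (1R)-1-[4-(benzyloxy)phenyl]-3-[2-hydroxy-4,6-bis(methoxymethoxy)phenyl]propan-1-ol | O[C@H](CCc1c(O)cc(OCOC)cc1OCOC)c1ccc(OCc2ccccc2)cc1 | intermediate
7 | (2S)-2-[4-(benzyloxy)phenyl]-5,7-bis(methoxymethoxy)chromane | COCOc1cc(OCOC)c2c(c1)O[C@H](c1ccc(OCc3ccccc3)cc1)CC2 | intermediate
8 | (2S)-2-[4-(benzyloxy)phenyl]-8-bromo-5,7-bis(methoxymethoxy)chromane | COCOc1cc(OCOC)c2c(c1Br)O[C@H](c1ccc(OCc3ccccc3)cc1)CC2 | intermediate
9 | 1-(2,4,6-trihydroxyphenyl)ethan-1-one | CC(=O)c1c(O)cc(O)cc1O | starting material
10 | 1-[2,4-bis(benzyloxy)-6-hydroxyphenyl]ethan-1-one | CC(=O)c1c(O)cc(OCc2ccccc2)cc1OCc1ccccc1 | intermediate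
11 | 1-[2,4-bis(benzyloxy)-6-{[2-(trimethylsilyl)ethoxy]methoxy}phenyl]ethan-1-one | CC(=O)c1c(OCOCC[Si](C)(C)C)cc(OCc2ccccc2)cc1OCc1ccccc1 | intermediate
12 | 1-[2,4-bis(benzyloxy)-6-{[2-(trimethylsilyl)ethoxy]methoxy}phenyl]-2-{(2S)-2-[4-(benzyloxy)phenyl]-5,7-bis(methoxymethoxy)chroman-8-yl}ethan-1-one | O=C(Cc1c(OCOC)cc(OCOC)c2c1O[C@H](c1ccc(OCc3ccccc3)cc1)CC2)c1c(OCOCC[Si](C)(C)C)cc(OCc2ccccc2)cc1OCc1ccccc1 | intermediate
13 | 4-(prop-2-en-1-yloxy)benzaldehyde | O=Cc1ccc(OCC=C)cc1 | starting material
14 | (2E)-3-[4-(allyloxy)phenyl]-1-[2,4-bis(benzyloxy)-6-{[2-(trimethylsilyl)ethoxy]methoxy}phenyl]-2-{(2S)-2-[4-(benzyloxy)phenyl]-5,7-bis(methoxymethoxy)chroman-8-yl}prop-2-en-1-one | O=C(c1c(OCOCC[Si](C)(C)C)cc(OCc2ccccc2)cc1OCc1ccccc1)/C(=C/c1ccc(OCC=C)cc1)c1c(OCOC)cc(OCOC)c2c1O[C@H](c1ccc(OCc3ccccc3)cc1)CC2 | intermediate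
15 | {(2S,3R)-3-[4-(allyloxy)phenyl]-2-{(2S)-2-[4-(benzyloxy)phenyl]-5,7-bis(methoxymethoxy)chroman-8-yl}oxiran-2-yl}[2,4-bis(benzyloxy)-6-{[2-(trimethylsilyl)ethoxy]methoxy}phenyl]methanone | O=C(c1c(OCOCC[Si](C)(C)C)cc(OCc2ccccc2)cc1OCc1ccccc1)[C@@]1(c2c(OCOC)cc(OCOC)c3c2O[C@H](c2ccc(OCc4ccccc4)cc2)CC3)O[C@@H]1c1ccc(OCC=C)cc1 | intermediate (not isolated)
16 | {(2S,3R)-3-[4-(allyloxy)phenyl]-2-{(2S)-2-[4-(benzyloxy)phenyl]-5,7-bis(methoxymethoxy)chroman-8-yl}oxiran-2-yl}[2,4-bis(benzyloxy)-6-hydroxyphenyl]methanone (formed as its phenoxide) | O=C(c1c(O)cc(OCc2ccccc2)cc1OCc1ccccc1)[C@@]1(c2c(OCOC)cc(OCOC)c3c2O[C@H](c2ccc(OCc4ccccc4)cc2)CC3)O[C@@H]1c1ccc(OCC=C)cc1 | intermediate (not isolated)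
17 | (2S,3S)-2-[4-(allyloxy)phenyl]-5,7-bis(benzyloxy)-3-{(2S)-2-[4-(benzyloxy)phenyl]-5,7-bis(methoxymethoxy)chroman-8-yl}-3-hydroxychroman-4-one | O=C1c2c(OCc3ccccc3)cc(OCc3ccccc3)cc2O[C@@H](c2ccc(OCC=C)cc2)[C@@]1(O)c1c(OCOC)cc(OCOC)c2c1O[C@H](c1ccc(OCc3ccccc3)cc1)CC2 | intermediate
18 | (2S,3S)-5,7-bis(benzyloxy)-3-{(2S)-2-[4-(benzyloxy)phenyl]-5,7-bis(methoxymethoxy)chroman-8-yl}-3-hydroxy-2-(4-hydroxyphenyl)chroman-4-one | O=C1c2c(OCc3ccccc3)cc(OCc3ccccc3)cc2O[C@@H](c2ccc(O)cc2)[C@@]1(O)c1c(OCOC)cc(OCOC)c2c1O[C@H](c1ccc(OCc3ccccc3)cc1)CC2 | intermediate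
19 | (3R)-5,7-bis(benzyloxy)-3-{(2S)-2-[4-(benzyloxy)phenyl]-5,7-bis(methoxymethoxy)chroman-8-yl}-3-hydroxy-2-(4-hydroxyphenyl)-2-methoxychroman-4-one, both C2 epimers (C2 left undefined in the SMILES) | O=C1c2c(OCc3ccccc3)cc(OCc3ccccc3)cc2OC(OC)(c2ccc(O)cc2)[C@@]1(O)c1c(OCOC)cc(OCOC)c2c1O[C@H](c1ccc(OCc3ccccc3)cc1)CC2 | intermediate
20 | (3R)-5,7-bis(benzyloxy)-3-{(2S)-2-[4-(benzyloxy)phenyl]-5,7-dihydroxychroman-8-yl}-3-hydroxy-2-(4-hydroxyphenyl)-2-methoxychroman-4-one, both C2 epimers | O=C1c2c(OCc3ccccc3)cc(OCc3ccccc3)cc2OC(OC)(c2ccc(O)cc2)[C@@]1(O)c1c(O)cc(O)c2c1O[C@H](c1ccc(OCc3ccccc3)cc1)CC2 | intermediate (not isolated)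
21 | (2R,3R,2''S)-tri-O-benzyl ether of 22 (benzyl on O5, O7, O4''') | O=C1c2c(OCc3ccccc3)cc(OCc3ccccc3)cc2O[C@@]2(c3ccc(O)cc3)Oc3cc(O)c4c(c3[C@@]12O)O[C@H](c1ccc(OCc3ccccc3)cc1)CC4 | intermediate
22 | CNP0208300.2, (2R,3R,2''S) | O=C1c2c(O)cc(O)cc2O[C@@]2(c3ccc(O)cc3)Oc3cc(O)c4c(c3[C@@]12O)O[C@H](c1ccc(O)cc1)CC4 | target

## Step count and risks

Total: 15 steps. Longest linear sequence: 13 steps (1 to 22 through steps 1–6 and 9–15). The ring A ketone 11 takes two steps in a side branch.

Least certain steps:

Step 11 (key step).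
- Most likely to go wrong: slow hydroperoxide addition and weak catalyst control of the enone face. The enone is trisubstituted, and its alpha-aryl group is di-ortho-substituted and twisted, a substrate type on which chiral phase-transfer catalysts are poorly documented.
- A second hazard is a base-induced acyloin-type shift of the C3 alkoxide if the fluoride stage is prolonged.
- A modest selectivity is tolerable, because the C3 epimer of 17 is a diastereomer and can be removed.
- Fallback, from 14 back to 15: Luche reduction (NaBH4, CeCl3·7H2O, MeOH) to the allylic alcohol F1 (both carbinol epimers). Shi epoxidation of this electron-rich trisubstituted alkene (fructose-derived ketone, KHSO5 as Oxone, K2CO3 buffer, MeCN–dimethoxymethane–H2O, 0 °C) to the epoxy alcohol F2, with the catalyst enantiomer chosen by the spiro transition-state model. Oxidation with Dess–Martin periodinane and NaHCO3 to 15, which is then treated with TBAF as in step 11 to reach 17. This replaces nucleophilic, ion-pair-controlled epoxidation by electrophilic, reagent-controlled epoxidation.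

Step 13.
- Most likely to go wrong: competing hydride abstraction from the flavan (C4''–H2 on the electron-rich ring D, C2''–H), or a 1,2-shift of ring D from C3 to the cationic C2. All of these positions are activated toward a quinone.
- Fallback, from 17 back to 20 and 21: ring D is made electron-poor before the oxidation, and the acid treatment is moved to a stage that has no ketal.
  - Cleave the MOM groups of 17 (HCl, MeOH–THF) to the diol F3.
  - Acetylate (Ac2O, pyridine) to the diacetate F4.
  - Deallylate (Pd(PPh3)4, PhSiH3) to the phenol F5.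
  - Oxidise with DDQ in MeOH as in step 13 to the methoxy ketal diacetate F6.
  - Methanolyse (K2CO3, MeOH, 0 °C) to release 20, and close with PPTS to 21.

Step 10.
- Most likely to go wrong: incomplete condensation, through reversal of the crowded aldol adduct, or formation of the Z isomer. The new alkene carries two twisted, di-ortho-substituted aryl groups.
- Fallback, from 12 and 13 back to 14: a kinetic aldol addition (LiN(SiMe3)2, THF, −78 °C) to the aldol F7 (diastereomer mixture), conversion into its mesylate F8 (MsCl, Et3N) and elimination with DBU, which equilibrates toward the E enone 14.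

Step 9.
- Most likely to go wrong: slow oxidative addition and reductive elimination at the di-ortho-alkoxy bromide, leading to loss of bromine by reduction or to self-condensation of the ketone.
- Fallback, from 11 and 8 back to 12, with the polarity reversed:
  - Riley oxidation of 11 (SeO2, dioxane–H2O, 80 °C) to the arylglyoxal F9.
  - Bromine–lithium exchange on 8 (n-BuLi, THF, −78 °C) to the aryllithium F10.
  - Addition of F10 to the aldehyde carbonyl of F9 to give the alpha-hydroxy ketone F11 (both carbinol epimers).
  - Reductive removal of the hydroxyl with SmI2 (THF–MeOH, −78 °C) to 12.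

Step 5.
- Most likely to go wrong: partial ionisation of the 4-benzyloxybenzylic alkoxyphosphonium intermediate, which would erode the configuration at C2''.
- Fallback, from 5 back to 7: cyclodehydration of 5 (PPTS, toluene, reflux, water removal) to the 4H-chromene F12. Asymmetric hydrogenation of its enol-ether double bond with an iridium phosphinooxazoline complex [Ir(cod)(L)]BArF (H2, 50 bar, CH2Cl2) then gives 7, with the ligand enantiomer chosen to give S. In this variant C2'' is set by hydrogen addition and not by substitution.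

## Further compounds

F1 | step 11 | (2E)-3-[4-(allyloxy)phenyl]-1-[2,4-bis(benzyloxy)-6-{[2-(trimethylsilyl)ethoxy]methoxy}phenyl]-2-{(2S)-2-[4-(benzyloxy)phenyl]-5,7-bis(methoxymethoxy)chroman-8-yl}prop-2-en-1-ol, both carbinol epimers | OC(c1c(OCOCC[Si](C)(C)C)cc(OCc2ccccc2)cc1OCc1ccccc1)/C(=C/c1ccc(OCC=C)cc1)c1c(OCOC)cc(OCOC)c2c1O[C@H](c1ccc(OCc3ccccc3)cc1)CC2
F2 | step 11 | {(2R,3R)-3-[4-(allyloxy)phenyl]-2-{(2S)-2-[4-(benzyloxy)phenyl]-5,7-bis(methoxymethoxy)chroman-8-yl}oxiran-2-yl}[2,4-bis(benzyloxy)-6-{[2-(trimethylsilyl)ethoxy]methoxy}phenyl]methanol, both carbinol epimers | OC(c1c(OCOCC[Si](C)(C)C)cc(OCc2ccccc2)cc1OCc1ccccc1)[C@@]1(c2c(OCOC)cc(OCOC)c3c2O[C@H](c2ccc(OCc4ccccc4)cc2)CC3)O[C@@H]1c1ccc(OCC=C)cc1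
F3 | step 13 | (2S,3S)-2-[4-(allyloxy)phenyl]-5,7-bis(benzyloxy)-3-{(2S)-2-[4-(benzyloxy)phenyl]-5,7-dihydroxychroman-8-yl}-3-hydroxychroman-4-one | O=C1c2c(OCc3ccccc3)cc(OCc3ccccc3)cc2O[C@@H](c2ccc(OCC=C)cc2)[C@@]1(O)c1c(O)cc(O)c2c1O[C@H](c1ccc(OCc3ccccc3)cc1)CC2
F4 | step 13 | 5'',7''-di-O-acetate of F3 | O=C1c2c(OCc3ccccc3)cc(OCc3ccccc3)cc2O[C@@H](c2ccc(OCC=C)cc2)[C@@]1(O)c1c(OC(C)=O)cc(OC(C)=O)c2c1O[C@H](c1ccc(OCc3ccccc3)cc1)CC2
F5 | step 13 | 5'',7''-di-O-acetate of F3 with free 4-hydroxyphenyl ring B | O=C1c2c(OCc3ccccc3)cc(OCc3ccccc3)cc2O[C@@H](c2ccc(O)cc2)[C@@]1(O)c1c(OC(C)=O)cc(OC(C)=O)c2c1O[C@H](c1ccc(OCc3ccccc3)cc1)CC2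
F6 | step 13 | 5'',7''-di-O-acetate of 20 (2-methoxy ketal, both C2 epimers) | O=C1c2c(OCc3ccccc3)cc(OCc3ccccc3)cc2OC(OC)(c2ccc(O)cc2)[C@@]1(O)c1c(OC(C)=O)cc(OC(C)=O)c2c1O[C@H](c1ccc(OCc3ccccc3)cc1)CC2
F7 | step 10 | 3-[4-(allyloxy)phenyl]-1-[2,4-bis(benzyloxy)-6-{[2-(trimethylsilyl)ethoxy]methoxy}phenyl]-2-{(2S)-2-[4-(benzyloxy)phenyl]-5,7-bis(methoxymethoxy)chroman-8-yl}-3-hydroxypropan-1-one, diastereomer mixture | O=C(c1c(OCOCC[Si](C)(C)C)cc(OCc2ccccc2)cc1OCc1ccccc1)C(C(O)c1ccc(OCC=C)cc1)c1c(OCOC)cc(OCOC)c2c1O[C@H](c1ccc(OCc3ccccc3)cc1)CC2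
F8 | step 10 | 3-O-methanesulfonate of F7 | O=C(c1c(OCOCC[Si](C)(C)C)cc(OCc2ccccc2)cc1OCc1ccccc1)C(C(OS(C)(=O)=O)c1ccc(OCC=C)cc1)c1c(OCOC)cc(OCOC)c2c1O[C@H](c1ccc(OCc3ccccc3)cc1)CC2
F9 | step 9 | 2-[2,4-bis(benzyloxy)-6-{[2-(trimethylsilyl)ethoxy]methoxy}phenyl]-2-oxoacetaldehyde | O=CC(=O)c1c(OCOCC[Si](C)(C)C)cc(OCc2ccccc2)cc1OCc1ccccc1
F10 | step 9 | {(2S)-2-[4-(benzyloxy)phenyl]-5,7-bis(methoxymethoxy)chroman-8-yl}lithium | [Li]c1c(OCOC)cc(OCOC)c2c1O[C@H](c1ccc(OCc3ccccc3)cc1)CC2
F11 | step 9 | 1-[2,4-bis(benzyloxy)-6-{[2-(trimethylsilyl)ethoxy]methoxy}phenyl]-2-{(2S)-2-[4-(benzyloxy)phenyl]-5,7-bis(methoxymethoxy)chroman-8-yl}-2-hydroxyethan-1-one, both carbinol epimers | O=C(c1c(OCOCC[Si](C)(C)C)cc(OCc2ccccc2)cc1OCc1ccccc1)C(O)c1c(OCOC)cc(OCOC)c2c1O[C@H](c1ccc(OCc3ccccc3)cc1)CC2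
F12 | step 5 | 2-[4-(benzyloxy)phenyl]-5,7-bis(methoxymethoxy)-4H-chromene | COCOc1cc(OCOC)c2c(c1)OC(c1ccc(OCc3ccccc3)cc1)=CC2
A1 | alternative 1 | (2S)-5-(benzyloxy)-2-[4-(benzyloxy)phenyl]-8-{[4-(benzyloxy)phenyl]ethynyl}chroman-7-ol | Oc1cc(OCc2ccccc2)c2c(c1C#Cc1ccc(OCc3ccccc3)cc1)O[C@H](c1ccc(OCc3ccccc3)cc1)CC2
A2 | alternative 1 | 1,5-bis(benzyloxy)-2-iodo-3-(methoxymethoxy)benzene | COCOc1cc(OCc2ccccc2)cc(OCc2ccccc2)c1I
A3 | alternative 1 | 3-[2,4-bis(benzyloxy)-6-(methoxymethoxy)benzoyl]-2-[4-(benzyloxy)phenyl]benzofuran fused through O7''/C8'' to (2S)-5-(benzyloxy)-2-[4-(benzyloxy)phenyl]chromane | O=C(c1c(OCOC)cc(OCc2ccccc2)cc1OCc1ccccc1)c1c(-c2ccc(OCc3ccccc3)cc2)oc2cc(OCc3ccccc3)c3c(c12)O[C@H](c1ccc(OCc2ccccc2)cc1)CC3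
A4 | alternative 2 | 5,7-bis(benzyloxy)-2-[4-(benzyloxy)phenyl]-3-{(2S)-5-(benzyloxy)-2-[4-(benzyloxy)phenyl]-7-hydroxychroman-8-yl}-4H-chromen-4-one | O=c1c(-c2c(O)cc(OCc3ccccc3)c3c2O[C@H](c2ccc(OCc4ccccc4)cc2)CC3)c(-c2ccc(OCc3ccccc3)cc2)oc2cc(OCc3ccccc3)cc(OCc3ccccc3)c12
A5 | alternative 2 | (2R,3R,2''S)-penta-O-benzyl ether of 22 (benzyl on O5, O7, O4', O5'', O4''') | O=C1c2c(OCc3ccccc3)cc(OCc3ccccc3)cc2O[C@@]2(c3ccc(OCc4ccccc4)cc3)Oc3cc(OCc4ccccc4)c4c(c3[C@@]12O)O[C@H](c1ccc(OCc3ccccc3)cc1)CC4
A6 | alternative 3 | (2E)-1-[2,4-bis(benzyloxy)-6-hydroxyphenyl]-3-{(2S)-5-(benzyloxy)-2-[4-(benzyloxy)phenyl]-7-(methoxymethoxy)chroman-8-yl}prop-2-en-1-one | O=C(/C=C/c1c(OCOC)cc(OCc2ccccc2)c2c1O[C@H](c1ccc(OCc3ccccc3)cc1)CC2)c1c(O)cc(OCc2ccccc2)cc1OCc1ccccc1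
A7 | alternative 3 | 5,7-bis(benzyloxy)-3-{(2S)-5-(benzyloxy)-2-[4-(benzyloxy)phenyl]-7-(methoxymethoxy)chroman-8-yl}-4H-chromen-4-one | O=c1c(-c2c(OCOC)cc(OCc3ccccc3)c3c2O[C@H](c2ccc(OCc4ccccc4)cc2)CC3)coc2cc(OCc3ccccc3)cc(OCc3ccccc3)c12
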